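**Plan**

- Ring B is numbered C1 (O-aryl), C2 (OH), C3 (H), C4 (Br), C5 (H), C6 (Br); ring A is the 2,4-dibromo-6-methoxyphenyl group.
- Retrosynthesis: the C2–OH bond goes back to C2–B. Ring B is then cut at C1–C6 and C2–C3, giving 3,5-dibromo-2-pyrone and an alkyne that carries the ring-A oxygen on one carbon and boron on the other.
- Enabling feature: ring B is a 1,2-dioxygenated benzene whose carbons C3, C4, C5, C6 carry H, Br, H, Br. This is exactly the pattern of C6, C5, C4, C3 of 3,5-dibromo-2-pyrone, so C1 and C2 can come from a two-carbon O/B-substituted alkyne.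
- The alkyne is cut at C(sp)–B to a terminal aryl ethynyl ether, which comes from the aryl vinyl ether and that from 2,4-dibromo-6-methoxyphenol, itself made from 2-methoxyaniline. The hindered diaryl ether oxygen is therefore joined to an unhindered carbon before ring B exists.
- Forward: ring A is bought and functionalised, the C2 unit is put on its oxygen and raised to the alkynyl boronate, ring B (the only ring made) is closed last by [4+2]/retro-[4+2], and C–B oxidation ends the route.
- Stereochemistry (remark on the chemistry): the target has no stereocentre and its diaryl ether axis is not expected to be configurationally stable, so it is a single achiral compound and nothing has to be controlled.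

Key step: step 7

**Route**

Step 1
Reactants: 1 2-methoxyaniline
Product: 2 2,4-dibromo-6-methoxyaniline
Conditions: NBS (2.05 equiv), MeCN, 0 °C → rt
Reagents that add atoms: N-bromosuccinimide, O=C1CCC(=O)N1Br
Why: Electrophilic aromatic bromination is steered by the amino group, the strongest donor, to its free para and ortho positions (both meta to OMe), and should stop at the dibromide because the remaining ring positions are meta to nitrogen.

Step 2
Reactants: 2 2,4-dibromo-6-methoxyaniline
Product: 4 2,4-dibromo-6-methoxyphenol, via diazonium hydrogensulfate 3 (not isolated)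
Conditions: NaNO2, H2SO4, AcOH–H2O, 0–5 °C; then aq. Cu(NO3)2 (excess), Cu2O (cat.), rt
Reagents that add atoms: water, O
Why: Diazotisation followed by copper-mediated hydroxy-dediazoniation (Sandmeyer-type hydroxylation) runs through the aryl radical at room temperature, which should spare this electron-poor, di-ortho-substituted diazonium ion the forcing thermal hydrolysis in which water could displace an activated bromide.

Step 3
Reactants: 4 2,4-dibromo-6-methoxyphenol; 5 2,4,6-trivinylcyclotriboroxane–pyridine complex
Product: 6 1,5-dibromo-3-methoxy-2-(vinyloxy)benzene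
Conditions: 5 (0.67 equiv), Cu(OAc)2 (1.0 equiv), pyridine (10 equiv), CH2Cl2, air, rt
Reagents that add atoms: none
Why: Chan–Lam O-vinylation (vinyl transfer from boron to a copper(II) phenoxide, then C–O reductive elimination) proceeds at room temperature, accepts di-ortho-halogenated phenols, leaves aryl bromides alone, and air returns the metal to copper(II).

Step 4
Reactants: 6 1,5-dibromo-3-methoxy-2-(vinyloxy)benzene
Product: 9 1,5-dibromo-2-(ethynyloxy)-3-methoxybenzene, via 1,2-dibromoethyl ether 7 (not isolated), via (Z)-2-bromovinyl ether 8 (not isolated)
Conditions: Br2 (1.0 equiv), CH2Cl2, −78 °C; solvent exchange; t-BuOK (3.0 equiv), THF, −78 °C → rt; pH 7 work-up, product kept cold in solution and used at once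
Reagents that add atoms: none
Why: Bromine adds to the electron-rich enol ether double bond much faster than it substitutes the deactivated arene, and tert-butoxide then effects two successive E2 dehydrobrominations (the second an anti elimination from the Z-bromovinyl ether), the classical bromination–double dehydrohalogenation route from a vinyl ether to an alkynyl ether; the aryl bromides do not react with alkoxide at this temperature.

Step 5
Reactants: 9 1,5-dibromo-2-(ethynyloxy)-3-methoxybenzene; 10 2-isopropoxy-4,4,5,5-tetramethyl-1,3,2-dioxaborolane
Product: 13 2-[(2,4-dibromo-6-methoxyphenoxy)ethynyl]-4,4,5,5-tetramethyl-1,3,2-dioxaborolane, via lithium acetylide 11 (not isolated), via lithium isopropoxyborate 12 (not isolated)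
Conditions: LiHMDS (1.05 equiv), THF, −78 °C; 10 (1.1 equiv), −78 °C; HCl (1.1 equiv, 2 M in Et2O), −78 °C → rt; filtration under Ar, used crude
Reagents that add atoms: none
Why: Deprotonation of the terminal alkyne, addition of the acetylide to the borate and collapse of the ate complex with one equivalent of anhydrous HCl is the standard synthesis of alkynyl pinacol boronates; LiHMDS causes no bromine–lithium exchange and is too weak to metalate the ring C–H between the bromines, and the liberated hexamethyldisilazane buffers excess acid away from the ynol ether.

Step 6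
Reactants: 14 coumalic acid
Product: 16 3,5-dibromo-2H-pyran-2-one, via 5-bromo-2-pyrone 15 (not isolated)
Conditions: NBS (2.5 equiv), LiOAc (0.2 equiv), MeCN–H2O (9:1), rt
Reagents that add atoms: N-bromosuccinimide, O=C1CCC(=O)N1Br
Why: Hunsdiecker-type bromodecarboxylation (bromonium attack at C5, the nucleophilic carbon of the ring enol ether that bears the carboxylate, then loss of CO2) is followed in the same pot by electrophilic bromination at C3, the other nucleophilic position of the pyrone, a one-pot process known for coumalic acid.

Step 7
Reactants: 13 2-[(2,4-dibromo-6-methoxyphenoxy)ethynyl]-4,4,5,5-tetramethyl-1,3,2-dioxaborolane; 16 3,5-dibromo-2H-pyran-2-one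
Product: 18 2-[3,5-dibromo-2-(2,4-dibromo-6-methoxyphenoxy)phenyl]-4,4,5,5-tetramethyl-1,3,2-dioxaborolane, via bridged lactone 17 (not isolated)
Conditions: 13 (1.3 equiv), 16 (1.0 equiv), BHT (cat.), toluene (0.5 M), sealed tube, 110 °C
Reagents that add atoms: none
Why: Proposed new method: the aryloxy oxygen polarises the alkyne so that its boron-bearing carbon is the nucleophilic terminus, which should bond first to C6 of the electron-poor pyrone (the δ-carbon of its dienoate) while the oxygen-bearing carbon closes onto C3 in an asynchronous inverse-electron-demand [4+2] cycloaddition, and the 2-oxabicyclo[2.2.2]octadienone 17 then loses CO2 irreversibly by retro-[4+2]. The closest known reactions are the thermal Diels–Alder/retro-Diels–Alder benzannulations of 2-pyrones with alkynylboronates and the cycloadditions of 3,5-dibromo-2-pyrone with enol ethers, in which the oxygenated carbon ends up next to the C3–Br bridgehead. Ring B is closed by intermolecular [4+2] cycloaddition forming C1–C6 and C2–C3 (target numbering), and cycloreversion of the lactone bridge delivers it directly as an arene with Br, H, Br, H in place. No stereocentre results, because the two bridgehead centres of 17 are lost on aromatisation. The step needs regioselectivity (O-carbon to pyrone C3, B-carbon to pyrone C6), which the donor oxygen should secure against the only weakly accepting boronate. It also needs the cycloaddition to outrun alkyne oligomerisation, which is helped by the di-ortho-substituted aryl group, the absence of any β-hydrogen for ketene formation, the moderate temperature and the radical inhibitor.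

Step 8
Reactants: 18 2-[3,5-dibromo-2-(2,4-dibromo-6-methoxyphenoxy)phenyl]-4,4,5,5-tetramethyl-1,3,2-dioxaborolane
Product: 19 3,5-dibromo-2-(2,4-dibromo-6-methoxyphenoxy)phenol
Conditions: 30% aq. H2O2, 1 M aq. NaOH, THF, 0 °C → rt; then aq. NH4Cl
Reagents that add atoms: hydrogen peroxide, OO
Why: Standard oxidation of an arylboronic ester: hydroperoxide adds to boron, the aryl group migrates from boron to oxygen, and the borate is hydrolysed, while aryl bromides, the methyl ether and the diaryl ether are untouched.

**Compound list**

1 | 2-methoxyaniline | COc1ccccc1N | starting material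
2 | 2,4-dibromo-6-methoxyaniline | COc1cc(Br)cc(Br)c1N | intermediate
3 | 2,4-dibromo-6-methoxybenzenediazonium hydrogensulfate | COc1cc(Br)cc(Br)c1[N+]#N.OS(=O)(=O)[O-] | intermediate (not isolated)
4 | 2,4-dibromo-6-methoxyphenol | COc1cc(Br)cc(Br)c1O | intermediate
5 | 2,4,6-trivinylcyclotriboroxane–pyridine complex | C=CB1OB(C=C)OB(C=C)O1.c1ccncc1 | starting material
6 | 1,5-dibromo-3-methoxy-2-(vinyloxy)benzene | COc1cc(Br)cc(Br)c1OC=C | intermediate
7 | 1,5-dibromo-2-(1,2-dibromoethoxy)-3-methoxybenzene (racemic) | COc1cc(Br)cc(Br)c1OC(Br)CBr | intermediate (not isolated)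
8 | 1,5-dibromo-2-{[(Z)-2-bromovinyl]oxy}-3-methoxybenzene | COc1cc(Br)cc(Br)c1O/C=C\Br | intermediate (not isolated)
9 | 1,5-dibromo-2-(ethynyloxy)-3-methoxybenzene | COc1cc(Br)cc(Br)c1OC#C | intermediate
10 | 2-isopropoxy-4,4,5,5-tetramethyl-1,3,2-dioxaborolane | CC(C)OB1OC(C)(C)C(C)(C)O1 | starting material
11 | lithium (2,4-dibromo-6-methoxyphenoxy)acetylide | COc1cc(Br)cc(Br)c1OC#C[Li] | intermediate (not isolated)
12 | lithium [(2,4-dibromo-6-methoxyphenoxy)ethynyl](isopropoxy)(pinacolato)borate | [Li+].COc1cc(Br)cc(Br)c1OC#C[B-]1(OC(C)C)OC(C)(C)C(C)(C)O1 | intermediate (not isolated)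
13 | 2-[(2,4-dibromo-6-methoxyphenoxy)ethynyl]-4,4,5,5-tetramethyl-1,3,2-dioxaborolane | COc1cc(Br)cc(Br)c1OC#CB1OC(C)(C)C(C)(C)O1 | intermediate
14 | coumalic acid (2-oxo-2H-pyran-5-carboxylic acid) | O=C(O)C1=COC(=O)C=C1 | starting material
15 | 5-bromo-2H-pyran-2-one | O=C1C=CC(Br)=CO1 | intermediate (not isolated)
16 | 3,5-dibromo-2H-pyran-2-one | O=C1OC=C(Br)C=C1Br | intermediate
17 | 4,6-dibromo-8-(2,4-dibromo-6-methoxyphenoxy)-7-(4,4,5,5-tetramethyl-1,3,2-dioxaborolan-2-yl)-2-oxabicyclo[2.2.2]octa-5,7-dien-3-one (racemic) | O=C1OC2C(Br)=CC1(Br)C(Oc1c(Br)cc(Br)cc1OC)=C2B1OC(C)(C)C(C)(C)O1 | intermediate (not isolated)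
18 | 2-[3,5-dibromo-2-(2,4-dibromo-6-methoxyphenoxy)phenyl]-4,4,5,5-tetramethyl-1,3,2-dioxaborolane | COc1cc(Br)cc(Br)c1Oc1c(B2OC(C)(C)C(C)(C)O2)cc(Br)cc1Br | intermediate
19 | 3,5-dibromo-2-(2,4-dibromo-6-methoxyphenoxy)phenol | COc1cc(Br)cc(Br)c1Oc1c(O)cc(Br)cc1Br | target

**Count and risks**

Total steps: 8. Longest linear sequence: 7 (steps 1, 2, 3, 4, 5, 7, 8); the pyrone branch is one step (step 6).

Step 7 (key step). The alkynyl boronate may oligomerise or lose boron by protonolysis faster than it adds to the pyrone, or the cycloaddition may take the reverse orientation and place boron next to the C–Br carbon. The fallback uses known chemistry and gives up the benzannulation. It sets out from phenol 4, which is joined by nucleophilic aromatic substitution to commercial 3,5-dibromo-2-fluorobenzaldehyde (K2CO3, DMF, 80–100 °C; fluoride activated by the ortho formyl group) to give 3,5-dibromo-2-(2,4-dibromo-6-methoxyphenoxy)benzaldehyde F1. Baeyer–Villiger oxidation with mCPBA in CH2Cl2 (aryl migration favoured by the ortho aryloxy group) should give 3,5-dibromo-2-(2,4-dibromo-6-methoxyphenoxy)phenyl formate F2. Methanolysis with K2CO3 in MeOH then returns the route at the target 19.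

Step 5. Deprotonation by the amide base may be incomplete, HCl may add across the acid-sensitive ynol ether while the ate complex is collapsed, and the alkynyl C–B bond may be protonolysed on handling. The fallback replaces the acetylide–borate sequence by a catalytic dehydrogenative C–H borylation of the terminal alkyne. It sets out from 9, which is treated with pinacolborane, a (cyclic alkyl)(amino)carbene copper(I) triflate catalyst and catalytic Et3N in an arene solvent at rt. This needs no strong base, no ate complex and no acid, and comes back at 13 without any new compound.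

Step 4. tert-Butoxide may substitute the α-bromo ether or add to the alkyne in place of eliminating, and the free terminal aryloxyacetylene may oligomerise during isolation. The fallback never sets the terminal alkyne free. It sets out from 6: Br2 and then DBU (CH2Cl2, −78 °C → rt) give, by way of 7, the bromovinyl ether 8, which is now isolated as a stable compound. NaHMDS (2.2 equiv, THF, −78 → −20 °C), a hindered non-nucleophilic amide, then effects the anti elimination and metalates in the same flask, the standard in situ entry to metal alkoxyacetylides, giving sodium (2,4-dibromo-6-methoxyphenoxy)acetylide F3. Borate 10 converts it into sodium [(2,4-dibromo-6-methoxyphenoxy)ethynyl](isopropoxy)(pinacolato)borate F4, and HCl in Et2O collapses this to 13, where the route is rejoined with steps 4 and 5 merged.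

**Further compounds**

F1 | step 7 | 3,5-dibromo-2-(2,4-dibromo-6-methoxyphenoxy)benzaldehyde | COc1cc(Br)cc(Br)c1Oc1c(C=O)cc(Br)cc1Br
F2 | step 7 | 3,5-dibromo-2-(2,4-dibromo-6-methoxyphenoxy)phenyl formate | COc1cc(Br)cc(Br)c1Oc1c(OC=O)cc(Br)cc1Br
F0 | step 5 | none | none
F3 | step 4 | sodium (2,4-dibromo-6-methoxyphenoxy)acetylide | COc1cc(Br)cc(Br)c1OC#C[Na]
F4 | step 4 | sodium [(2,4-dibromo-6-methoxyphenoxy)ethynyl](isopropoxy)(pinacolato)borate | [Na+].COc1cc(Br)cc(Br)c1OC#C[B-]1(OC(C)C)OC(C)(C)C(C)(C)O1
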